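Follow one substrate molecule through the flask and ask for its chances at each fork.

- north: substrate 0.95 M; partner 1 equiv; run made earlier
- flask: substrate 0.63 M; partner 1.00 equiv; time 8.0 min

north run (percent of the substrate charged)

| time / s | side product B / % | target / % | substrate / % | side product C / % | side product A / % |
|---|---|---|---|---|---|
| 10.0 | 18 | 2 | 74 | 0 | 3 |
| 15.0 | 22 | 5 | 70 | 0 | 6 |
| 25.0 | 29 | 8 | 55 | 1 | 10 |
| 50.0 | 39 | 12 | 33 | 4 | 11 |
| 90.0 | 46 | 14 | 24 | 8 | 15 |

(each reading ± 1.5 percentage points)

* the species that holds most of what was charged as substrate, at 8.0 min (side product A / target / substrate / side product B / side product C)
* the largest share itself, whichever of these holds it, in percent of the substrate charged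

- a species is counted by the substrate in it: one side product B or side product C counts as two
- the earlier runs were read with a standard deviation of 1.5 percentage points
- what may be going on: partner -> decomposed reagent; substrate -> side product A; 2 substrate -> side product B; substrate + target -> side product C; substrate + partner -> target

1. Let f be the fraction of the charge still substrate. In the proposed steps, loss to side product A goes with f and loss to side product B with f squared, while the target and side product C arms go with f and with the charge.

2. Summing the north readings gives the time integrals 41.0 s for f and 22.8 s for f squared.

3. Scaling the charge-following arms by 0.663 for the flask, I get 1.85, the fork number: the rate into side product B at the full charge over the other arms together, a selectivity factor. In this reckoning the odds for side product B at fraction f are the fork number times f, to one.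

4. By my reckoning the other arms by themselves leave 3.12% of the charge as substrate at 8.0 min, hardly any, so I average the chance from the full charge down to nothing.

5. The chord gives a floor of 32.5%, the chance at half the charge a ceiling of 48.1%, and the exact average 43.4%. I give side product A 28.7%, less than that.

6. The forecast names side product B at 49%, just above my ceiling, and opens: “Side product B is the main sink”.

    partner → decomposed reagent (k = 7.20 × 10⁻⁴ s⁻¹)
    substrate → side product A (k = 0.00370 s⁻¹)
    2 substrate → side product B (k = 0.0110 L mol⁻¹ s⁻¹)
    substrate + target → side product C (k = 0.0160 L mol⁻¹ s⁻¹)
    substrate + partner → target (k = 0.00420 L mol⁻¹ s⁻¹)

In the flask side product B holds 45.9%, above my average and below my ceiling, and at 80.0 min it holds 46.0%. From 0.800 min, with 46.4% still substrate, the fork number promises 12.9% more side product B, and the flask adds 14 percentage points. For the neighbour flask with 0.25 M of substrate, the same north sums give a fork number of 1.05 and a share of 31.6%, and at 8.00 min that neighbour flask holds 33.2% as side product B.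

The runs come from a simulation for an exercise; scatter was added.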